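**Retrosynthetic overview**

1. Feature: in ring B (C5, C6, C7, C8, C9, C10, C1) the oxygenated carbons C6 and C10 flank the unit C7–C8(=C14)–C9, so ring B is a cyclopentane-1,3-dione ring (C6, C7, C10, C1, C5) fused to ring A (C1–C5) into which propadiene (C8, C9, C14) is inserted. β is the face of the C15 methyl on C1, α the face of H5 in the target.
2. Target 25 ⇐ triol ester 24 (epoxidation of C8=C14 directed by 9α-OH) ⇐ trans-fused dienone 18 (OsO4 on C9=C10, deconjugation, SmI2 at C6, isovaleroylation). Every α oxygen on ring B is placed opposite the β angular methyl.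
3. 18 ⇐ cis-fused 6,10-dione 13: C6 masked by hydroxyl-directed reduction, Shapiro olefination at C10, re-oxidation and base equilibration, which is where C5 is inverted to the trans fusion.
4. 13 ⇐ cis-diquinane dione 10 + propadiene: enone–allene photocycloaddition (C7–C8, C9–C10), then retro-aldol cleavage of C7–C10. The seven-membered ring B is the last ring formed.
5. 10 ⇐ 3-methylcyclopent-2-en-1-one (ring A): asymmetric conjugate furylation with aldol trapping, isopropylcerium addition, furan-to-acid oxidation, then Claisen closure of the five-membered dione ring.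

Key step: step 6

Remark: the carbinol carbon made in step 1 and the C6 carbinol of step 7 are formed without control and are oxidised again (steps 3 and 10), so these two centres are left open in the SMILES.

**Route**

Step 1
Reactants: 1 3-methylcyclopent-2-en-1-one; 2 furan; 3 acetaldehyde
Product: 5 3-(furan-2-yl)-2-(1-hydroxyethyl)-3-methylcyclopentan-1-one (C1: methyl β and furyl α; C5 side chain β), via aluminium enolate 4 (not isolated)
Conditions: 2, nBuLi, Et2O, 0 °C; Me2AlCl, −30 °C; then 1, Cu(O2CC4H3S) (copper thiophene-2-carboxylate, 5 mol%), chiral aminophosphine Ph2PN[CH(CH3)Ph]2 (SimplePhos, enantiomer chosen for the C1 configuration shown), Et2O, −20 °C; MeLi, −78 °C; 3; aq. NH4Cl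
Reagents that add atoms: none
Why: Copper-catalysed asymmetric conjugate addition of an aryl-alane to a β-methyl cyclic enone is an established route to all-carbon quaternary centres and the ligand sets C1, while the regiodefined aluminium enolate (activated as its ate complex) should add to acetaldehyde at C5 in an aldol reaction from the face opposite the furyl group.

Step 2
Reactants: 5 3-(furan-2-yl)-2-(1-hydroxyethyl)-3-methylcyclopentan-1-one
Product: 6 3-(furan-2-yl)-2-(1-hydroxyethyl)-3-methyl-1-(propan-2-yl)cyclopentan-1-ol (4β-OH; 4α-isopropyl)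
Conditions: iPrMgCl (3.5 equiv), CeCl3 (anhydrous), THF, −78 → 0 °C
Reagents that add atoms: isopropylmagnesium chloride, CC(C)[Mg]Cl
Why: Organocerium 1,2-addition avoids enolisation and reduction, and the reagent should approach C4 anti to the vicinal C5 side chain and to the pseudoaxial C15 methyl, that is from the α face, which puts isopropyl α and the hydroxyl β.

Step 3
Reactants: 6 furyl diol
Product: 7 2-acetyl-3-hydroxy-1-methyl-3-(propan-2-yl)cyclopentane-1-carboxylic acid (acetyl β and trans to CO2H)
Conditions: RuCl3 (cat.), NaIO4, CCl4/MeCN/H2O, rt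
Reagents that add atoms: sodium periodate, [Na+].[O-]I(=O)(=O)=O; water, O
Why: Catalytic RuO4 oxidation degrades the 2-furyl group to the C10 carboxylic acid and oxidises the secondary carbinol to the methyl ketone in the same operation, while the tertiary alcohol and the three ring stereocentres are untouched.

Step 4
Reactants: 7 keto acid
Product: 8 methyl 2-acetyl-3-hydroxy-1-methyl-3-(propan-2-yl)cyclopentane-1-carboxylate (acetyl trans to ester)
Conditions: TMSCHN2, PhMe/MeOH, 0 °C
Reagents that add atoms: trimethylsilyldiazomethane, C[Si](C)(C)C=[N+]=[N-]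
Why: Esterification with TMSCHN2 runs under neutral conditions that leave the tertiary β-hydroxy ketone intact.

Step 5
Reactants: 8 trans keto ester
Product: 10 cis-diquinane dione drawn as its enol (4β-OH; 4α-isopropyl; 1β-CH3; 5β-H), via cis keto ester 9 (not isolated)
Conditions: KHMDS (3.3 equiv), THF, −78 °C → rt; then 1 M HCl, 0 °C
Reagents that add atoms: none
Why: Intramolecular Claisen (Dieckmann-type) condensation, in which excess amide base holds the alcohol as alkoxide and the ketone as enolate (blocking retro-aldol cleavage and E1cB loss of oxygen), enolate equilibration inverts C5 by reprotonation from the β face, and only the cis keto ester 9 can close to the five-membered dione, which is withdrawn as its stabilised enolate.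

Step 6
Reactants: 10 cis-diquinane dione (enol form); 11 propadiene
Product: 13 cis-fused hydroazulene-6,10-dione with exocyclic C8=C14 methylene (4β-OH; 4α-isopropyl; 1β-CH3; 5β-H), via cyclobutanol 12 (not isolated)
Conditions: hν (medium-pressure Hg lamp, borosilicate filter), 11 (excess), CH2Cl2, −50 °C, partial conversion; no amine or other base; neutral silica
Reagents that add atoms: none
Why: Excitation of the enolised dione gives the triplet enone, which adds propadiene stepwise through a 1,4-biradical in the head-to-head sense (central allene carbon to the α carbon C7, terminal carbon to the oxygen-bearing C10) and closes the four-membered ring by radical recombination; the methylenecyclobutanol 12 is a strained β-hydroxy ketone and undergoes retro-aldol cleavage of the C7–C10 bond, which enlarges the five-membered dione ring by two atoms into seven-membered ring B. The closest known reactions are the De Mayo reaction of cyclic 1,3-diketone enols with alkenes and the photocycloaddition of allene to cyclic enones. No lasting stereocentre is made: the cyclobutane carbons end as C=O and CH2, and C5 keeps its cis configuration because the retro-aldol enol lies on the C7 side and no base is present, so the fusion is inverted later, in step 10. The step needs head-to-head regiochemistry, which is the intrinsic preference of triplet cyclic enones towards allene, and it does not matter which enol tautomer reacts because the inserted C7–C8(=C14)–C9 unit is symmetric. Base is excluded because C7–H and C9–H of the product are far more acidic than C5–H and an amine would move the C8=C14 alkene into conjugation; photochemical 1,3-acyl shifts of the β,γ-unsaturated ketones are degenerate here, and irradiation is stopped early to limit other secondary photoreactions.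

Step 7
Reactants: 13 cis-fused 6,10-dione
Product: 14 cis-fused 4,6-dihydroxy-10-ketone with C8=C14 methylene
Conditions: Me4NBH(OAc)3, AcOH/MeCN, −30 °C
Reagents that add atoms: none
Why: Hydroxyl-directed triacetoxyborohydride reduction (Evans–Saksena type), in which the reagent exchanges onto the 4-hydroxyl and delivers hydride intramolecularly to C6 only, leaving the unactivated neopentyl C10 ketone and (in the mildly acidic medium) the exocyclic alkene in place.

Step 8
Reactants: 14 hydroxy ketone
Product: 15 C10 2,4,6-triisopropylbenzenesulfonylhydrazone of 14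
Conditions: 2,4,6-triisopropylbenzenesulfonohydrazide, THF, rt, no acid
Reagents that add atoms: 2,4,6-triisopropylbenzenesulfonohydrazide, NNS(=O)(=O)c1c(C(C)C)cc(C(C)C)cc1C(C)C
Why: Condensation of the remaining ketone with the arenesulfonyl hydrazide gives the hydrazone needed for the Shapiro reaction, and running it without acid avoids migration of the exocyclic alkene.

Step 9
Reactants: 15 hydrazone
Product: 16 cis-fused 4,6-diol with C8=C14 and C9=C10 alkenes
Conditions: nBuLi (4.5 equiv), THF/TMEDA, −78 → 0 °C; H2O
Reagents that add atoms: none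
Why: Shapiro reaction: after deprotonation of the two hydroxyls and N–H, the only α-hydrogens (C9) are removed, loss of sulfinate and N2 gives the C10 vinyllithium, and protonation leaves the C9=C10 alkene conjugated to the exocyclic methylene.

Step 10
Reactants: 16 diene diol
Product: 18 trans-fused dienone (C6 ketone; C7=C8 bearing the C14 methyl; C9=C10; 5α-H), via cis-fused 6-ketone 17 (not isolated)
Conditions: DMP, NaHCO3, CH2Cl2, 0 °C → rt; filtration; then DBU, PhMe, 60 °C
Reagents that add atoms: none
Why: Dess–Martin oxidation restores the C6 ketone and the amidine then equilibrates it: the alkene moves into conjugation to the linear dienone (the quaternary C1 blocks further migration) and C5 epimerises through the C6 enol to the trans fusion, which relieves the cis isopropyl/C6 interaction, allows a 4-OH···O=C6 hydrogen bond and fits the flattened dienone ring.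

Step 11
Reactants: 18 trans-fused dienone
Product: 19 9α,10α-dihydroxy enone
Conditions: OsO4 (cat.), NMO, acetone/H2O, 0 °C
Reagents that add atoms: osmium tetroxide, O=[Os](=O)(=O)=O; N-methylmorpholine N-oxide, C[N+]1([O-])CCOCC1; water, O
Why: Catalytic OsO4 dihydroxylation takes the electron-richer γ,δ-alkene of the dienone and should occur from the α face, opposite the angular C15 methyl on the adjacent C1, which sets the cis 9α,10α-diol.

Step 12
Reactants: 19 diol enone
Product: 20 9,10-O-isopropylidene enone
Conditions: Me2C(OMe)2, PPTS, acetone, rt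
Reagents that add atoms: 2,2-dimethoxypropane, COC(C)(C)OC
Why: Acetonide formation on the cis-1,2-diol protects both secondary hydroxyls for the enolate chemistry and the acylation that follow.

Step 13
Reactants: 20 acetonide enone
Product: 21 β,γ-unsaturated 6-ketone with exocyclic C8=C14 methylene
Conditions: KHMDS (2.3 equiv), THF, −78 °C; then AcOH, −78 °C
Reagents that add atoms: none
Why: Deconjugative protonation: the unhindered γ-methyl (C14) is deprotonated to the extended dienolate (C5–H is shielded by two quaternary neighbours and the adjacent alkoxide, C9–H is tertiary and oxygen-substituted), and kinetic protonation at the α carbon C7 restores the exocyclic alkene.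

Step 14
Reactants: 21 deconjugated ketone
Product: 22 6α-alcohol (4β,6α-diol; acetonide; C8=C14)
Conditions: SmI2, THF/MeOH, −78 → 0 °C
Reagents that add atoms: none
Why: SmI2 reduction of a β-hydroxy ketone, in which samarium chelated between the 4-oxygen and the ketyl oxygen should place the C6–O bond equatorial and anti to the angular methyl (6α, the more stable arrangement), while the isolated alkene and the acetonide are inert to SmI2 without additives.

Step 15
Reactants: 22 6α-alcohol
Product: 23 6α-(3-methylbutanoyl)oxy acetonide
Conditions: isovaleric anhydride, DMAP, Et3N, CH2Cl2, rt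
Reagents that add atoms: isovaleric anhydride, CC(C)CC(=O)OC(=O)CC(C)C
Why: DMAP-catalysed acylation esterifies the equatorial secondary 6-hydroxyl, whereas the hindered tertiary 4-hydroxyl does not react.

Step 16
Reactants: 23 ester acetonide
Product: 24 6α-(3-methylbutanoyl)oxy 4β,9α,10α-triol with C8=C14 methylene
Conditions: AcOH/H2O (4:1), 35 °C
Reagents that add atoms: none
Why: Mild aqueous acid hydrolysis removes the acetonide and leaves the ester, the tertiary alcohol and the 1,1-disubstituted alkene untouched.

Step 17
Reactants: 24 triol ester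
Product: 25 CNP0307265.1 (target)
Conditions: VO(acac)2 (cat.), tBuOOH, PhMe, 0 °C → rt
Reagents that add atoms: tert-butyl hydroperoxide, CC(C)(C)OO
Why: Vanadium-catalysed hydroxyl-directed epoxidation, in which the allylic 9α-hydroxyl binds the vanadium peroxide and delivers oxygen to the α face of the only alkene, giving the spiro-epoxide with its oxygen cis to the 9α-hydroxyl.

**Compound list**

1 | 3-methylcyclopent-2-en-1-one | CC1=CC(=O)CC1 | starting material
2 | furan | c1ccoc1 | starting material
3 | acetaldehyde | CC=O | starting material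
4 | dimethylaluminium enolate of 3-(furan-2-yl)-3-methylcyclopentanone (enolate C4=C5; C1 methyl β, furyl α) | o1cccc1[C@@]2(C)CCC(O[Al](C)C)=C2 | intermediate (not isolated)
5 | 3-(furan-2-yl)-2-(1-hydroxyethyl)-3-methylcyclopentan-1-one, side chain trans to furyl, carbinol centre open | o1cccc1[C@@]2(C)CCC(=O)[C@@H]2C(C)O | intermediate
6 | 3-(furan-2-yl)-2-(1-hydroxyethyl)-3-methyl-1-(propan-2-yl)cyclopentan-1-ol (4β-OH, 4α-isopropyl) | o1cccc1[C@@]2(C)CC[C@@](O)(C(C)C)[C@@H]2C(C)O | intermediate
7 | 2-acetyl-3-hydroxy-1-methyl-3-(propan-2-yl)cyclopentane-1-carboxylic acid (acetyl trans to CO2H) | OC(=O)[C@@]1(C)CC[C@@](O)(C(C)C)[C@@H]1C(C)=O | intermediate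
8 | methyl ester of 7 (acetyl trans to ester) | COC(=O)[C@@]1(C)CC[C@@](O)(C(C)C)[C@@H]1C(C)=O | intermediate
9 | C5 epimer of 8 (acetyl cis to ester) | COC(=O)[C@@]1(C)CC[C@@](O)(C(C)C)[C@H]1C(C)=O | intermediate (not isolated)
10 | cis-diquinane 6,10-dione as its enol (4β-OH, 4α-isopropyl, 1β-CH3, 5β-H) | O=C1C=C(O)[C@@]2(C)CC[C@@](O)(C(C)C)[C@@H]12 | intermediate (key-step precursor)
11 | propadiene | C=C=C | starting material
12 | methylenecyclobutanol photoadduct (C7–C8 and C9–C10 formed; the two cyclobutane centres at C7 and C10 are transient and left open) | O=C1C2C(=C)CC2(O)[C@@]3(C)CC[C@@](O)(C(C)C)[C@@H]13 | intermediate (not isolated)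
13 | cis-fused hydroazulene-6,10-dione with exocyclic C8=C14 methylene | O=C1CC(=C)CC(=O)[C@@]2(C)CC[C@@](O)(C(C)C)[C@@H]12 | intermediate (key-step product)
14 | cis-fused 4,6-dihydroxy-10-ketone, C6 centre open | OC1CC(=C)CC(=O)[C@@]2(C)CC[C@@](O)(C(C)C)[C@@H]12 | intermediate
15 | C10 2,4,6-triisopropylbenzenesulfonylhydrazone of 14 | OC1CC(=C)CC(=NNS(=O)(=O)c3c(C(C)C)cc(C(C)C)cc3C(C)C)[C@@]2(C)CC[C@@](O)(C(C)C)[C@@H]12 | intermediate
16 | cis-fused 4,6-diol with C8=C14 and C9=C10 alkenes | OC1CC(=C)C=C[C@@]2(C)CC[C@@](O)(C(C)C)[C@@H]12 | intermediate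
17 | cis-fused β,γ-unsaturated 6-ketone | O=C1CC(=C)C=C[C@@]2(C)CC[C@@](O)(C(C)C)[C@@H]12 | intermediate (not isolated)
18 | trans-fused dienone (5α-H) | O=C1C=C(C)C=C[C@@]2(C)CC[C@@](O)(C(C)C)[C@H]12 | intermediate
19 | 9α,10α-dihydroxy enone | O=C1C=C(C)[C@@H](O)[C@@H](O)[C@@]2(C)CC[C@@](O)(C(C)C)[C@H]12 | intermediate
20 | 9,10-O-isopropylidene enone | O=C1C=C(C)[C@@H](O3)[C@@H](OC3(C)C)[C@@]2(C)CC[C@@](O)(C(C)C)[C@H]12 | intermediate
21 | 9,10-O-isopropylidene 6-ketone with exocyclic C8=C14 | O=C1CC(=C)[C@@H](O3)[C@@H](OC3(C)C)[C@@]2(C)CC[C@@](O)(C(C)C)[C@H]12 | intermediate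
22 | 6α-alcohol of 21 | O[C@H]1CC(=C)[C@@H](O3)[C@@H](OC3(C)C)[C@@]2(C)CC[C@@](O)(C(C)C)[C@H]12 | intermediate
23 | 6α-isovalerate of 22 | CC(C)CC(=O)O[C@H]1CC(=C)[C@@H](O3)[C@@H](OC3(C)C)[C@@]2(C)CC[C@@](O)(C(C)C)[C@H]12 | intermediate
24 | 6α-isovalerate 4β,9α,10α-triol with C8=C14 | CC(C)CC(=O)O[C@H]1CC(=C)[C@@H](O)[C@@H](O)[C@@]2(C)CC[C@@](O)(C(C)C)[C@H]12 | intermediate
25 | CNP0307265.1 | CC(C)CC(=O)O[C@H]1C[C@]2(CO2)[C@@H](O)[C@@H](O)[C@@]2(C)CC[C@@](O)(C(C)C)[C@H]12 | target

**Step count**

Total: 17 steps. Longest linear sequence: 17 steps (from 1).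

**Three steps most likely to fail**

Step 6 (photocycloaddition and retro-aldol). What may go wrong: secondary photoreactions of the β,γ-unsaturated diketone product under continued irradiation, competing head-to-tail addition, or migration of the exocyclic alkene during isolation. Fallback, a stepwise De Mayo sequence: from 10, TBSCl and imidazole should give the tert-butyldimethylsilyl enol ether F1 (either enol regioisomer serves, since both converge). Irradiation of F1 with propadiene should give the silyloxy methylenecyclobutane F2, whose chromophore is a saturated ketone, so the photolysis can be run to completion. HF·pyridine in MeCN at −20 °C, in the dark and without base, then frees the cyclobutanol, which fragments to 13.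

Step 5 (Claisen closure with inversion at C5). What may go wrong: incomplete epimerisation at C5 under the amide base, or retro-aldol opening of ring A during equilibration with loss of the C4 configuration. Fallback, which introduces the C4 hydroxyl only after the bicycle exists: from 5, TBSOTf and 2,6-lutidine give the silyl ether F3. RuCl3/NaIO4 gives the keto acid F4 and TMSCHN2 its methyl ester F5. KHMDS and PhNTf2 give the kinetic C3=C4 enol triflate F6, and iPrMgCl with Fe(acac)3 (cat.) in THF/NMP at −30 °C couples it to the isopropyl cyclopentene F7. HF·pyridine gives the alcohol F8 and DMP the methyl ketone F9, which has no β-oxygen. KOtBu in tBuOH/THF then epimerises C5 safely and closes the diquinane ene-dione F10. Mukaiyama hydration (Mn(dpm)3 cat., PhSiH3, O2, iPrOH; then PPh3) puts the hydroxyl on C4 from the convex β face and gives 10.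

Step 14 (C6 reduction). What may go wrong: poor facial selectivity, with hydrogen delivered to the less hindered α face of C6 to give the axial 6β-alcohol. Fallback, reduction then inversion: from 21, LiBH(sBu)3 in THF at −78 °C should give the 6β-alcohol F11 by equatorial attack. Mitsunobu reaction with 4-nitrobenzoic acid (PPh3, DIAD) inverts C6 to the 6α-4-nitrobenzoate F12, and K2CO3 in MeOH returns the route to 22.

**Further compounds**

F1 | step 6 | tert-butyldimethylsilyl enol ether of 10 | O=C1C=C(O[Si](C)(C)C(C)(C)C)[C@@]2(C)CC[C@@](O)(C(C)C)[C@@H]12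
F2 | step 6 | silyloxy methylenecyclobutane photoadduct (cyclobutane centres open) | O=C1C2C(=C)CC2(O[Si](C)(C)C(C)(C)C)[C@@]3(C)CC[C@@](O)(C(C)C)[C@@H]13
F3 | step 5 | tert-butyldimethylsilyl ether of 5 | o1cccc1[C@@]2(C)CCC(=O)[C@@H]2C(C)O[Si](C)(C)C(C)(C)C
F4 | step 5 | 2-[1-(silyloxy)ethyl]-1-methyl-3-oxocyclopentane-1-carboxylic acid | OC(=O)[C@@]1(C)CCC(=O)[C@@H]1C(C)O[Si](C)(C)C(C)(C)C
F5 | step 5 | methyl ester of F4 | COC(=O)[C@@]1(C)CCC(=O)[C@@H]1C(C)O[Si](C)(C)C(C)(C)C
F6 | step 5 | C3=C4 enol triflate of F5 | COC(=O)[C@@]1(C)CC=C(OS(=O)(=O)C(F)(F)F)[C@@H]1C(C)O[Si](C)(C)C(C)(C)C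
F7 | step 5 | 4-isopropyl cyclopentene ester (C3=C4) | COC(=O)[C@@]1(C)CC=C(C(C)C)[C@@H]1C(C)O[Si](C)(C)C(C)(C)C
F8 | step 5 | desilylated alcohol of F7 | COC(=O)[C@@]1(C)CC=C(C(C)C)[C@@H]1C(C)O
F9 | step 5 | methyl ketone from F8 | COC(=O)[C@@]1(C)CC=C(C(C)C)[C@@H]1C(C)=O
F10 | step 5 | cis-diquinane dione (enol) with C3=C4 isopropyl alkene | O=C1C=C(O)[C@@]2(C)CC=C(C(C)C)[C@@H]12
F11 | step 14 | 6β-alcohol (C6 epimer of 22) | O[C@@H]1CC(=C)[C@@H](O3)[C@@H](OC3(C)C)[C@@]2(C)CC[C@@](O)(C(C)C)[C@H]12
F12 | step 14 | 6α-(4-nitrobenzoate) of 22 | O=C(O[C@H]1CC(=C)[C@@H](O3)[C@@H](OC3(C)C)[C@@]2(C)CC[C@@](O)(C(C)C)[C@H]12)c1ccc(cc1)[N+](=O)[O-]
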